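**Plan**

1. Numbering: C1 (ester-bearing alkene carbon), C2, C3, ring-fusion C4, quaternary C5, C6 (CHCl), C7, C8 (CHOH), ring-fusion C9 (methyl), C10 (bears formyl C11). Ring A = C1–C2–C3–C4–C9–C10, ring B = C4–C9. α is the face of the C9 methyl, β the opposite face.
2. Enabling feature: ring B has methyls on C5 and C9 and heteroatoms on C6 and C8, so it is a masked 2,4-dimethylphenol (oxygen on C6) whose para carbon is the quaternary C9 and whose C4 carries the C3–C2–C1 arm. C10 is allylic to the C1=C2 enoate, so C9–C10 is the bond a phenolate para carbon makes with a π-allyl terminus.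
3. Retrosynthetic cuts, in order: C11 aldehyde to alcohol; side-chain C=C (cross-metathesis); C6–Cl and C6–H back to the C6 ketone; C5–allyl and C4–H back to the C4=C5 enone; C8–O back to C7=C8 of a 2,5-cyclohexadienone; C9–C10 (ring A) back to a phenol with an allylic carbonate at C2; C1–CO2Me and the C2–C1 bond back to an arylacetic Weinreb amide and a silyl propargyl ether.
4. Forward: the arene that becomes ring B is made first, the C1/C10/C11 chain is attached by acetylide acylation, ring A closes in the dearomatization, and ring B is then functionalized.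
5. Stereochemistry: C2 comes from Noyori transfer hydrogenation and is relayed to C10 and C9 in the ring closure (alkene geometry from trans-hydrostannation). C8, C4, C5 and C6 follow from reagent approach on the β face, anti to the C9 methyl, with hydrogen the last group delivered to C6. The E alkene comes from metathesis.

Key step: step 12

Remark: the (S,S)-TsDPEN ruthenium catalyst is assumed to give the (S)-carbinol, as it does with simple alkynyl ketones; if the sense were opposite, the (R,R) catalyst would be used.

**Route**

Step 1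
Reactants: 1 2-(2,6-dimethylphenyl)acetic acid
Product: 2 2-(3-bromo-2,6-dimethylphenyl)acetic acid
Conditions: Br2 (1.05 equiv), AcOH, rt, dark
Reagents that add atoms: bromine, BrBr
Why: electrophilic aromatic bromination should go to C3, which is ortho to one methyl and para to the other and has a symmetry-equivalent twin at C5, so a single monobromide is expected.

Step 2
Reactants: 2 2-(3-bromo-2,6-dimethylphenyl)acetic acid
Product: 3 2-(3-hydroxy-2,6-dimethylphenyl)acetic acid
Conditions: Pd2(dba)3 (cat.), tBuXPhos (cat.), KOH, 1,4-dioxane/H2O, 100 °C; then aq. HCl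
Reagents that add atoms: potassium hydroxide, [K+].[OH-]
Why: palladium-catalysed hydroxylation of an aryl bromide with hydroxide (Buchwald-type C–O coupling) tolerates a carboxylate and one ortho methyl group.

Step 3
Reactants: 3 2-(3-hydroxy-2,6-dimethylphenyl)acetic acid
Product: 4 2-(3-hydroxy-2,6-dimethylphenyl)-N-methoxy-N-methylacetamide
Conditions: MeNHOMe·HCl, EDCI, HOBt, iPr2NEt, CH2Cl2, 0 °C to rt
Reagents that add atoms: N,O-dimethylhydroxylamine hydrochloride, CNOC.Cl
Why: carbodiimide amide coupling gives the Weinreb amide, the amine being a far better acyl acceptor than the hindered phenol.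

Step 4
Reactants: 4 2-(3-hydroxy-2,6-dimethylphenyl)-N-methoxy-N-methylacetamide
Product: 5 2-[3-(tert-butyldimethylsilyloxy)-2,6-dimethylphenyl]-N-methoxy-N-methylacetamide
Conditions: TBSCl, imidazole, DMF, rt
Reagents that add atoms: tert-butyldimethylsilyl chloride, CC(C)(C)[Si](C)(C)Cl
Why: standard silylation masks the phenol for the organolithium step and for later selective carbonate formation.

Step 5
Reactants: 6 prop-2-yn-1-ol
Product: 7 tert-butyldimethyl(prop-2-yn-1-yloxy)silane
Conditions: TBSCl, imidazole, CH2Cl2, 0 °C to rt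
Reagents that add atoms: tert-butyldimethylsilyl chloride, CC(C)(C)[Si](C)(C)Cl
Why: standard silylation of a primary alcohol provides the C1/C10/C11 unit as a terminal alkyne.

Step 6
Reactants: 5 2-[3-(tert-butyldimethylsilyloxy)-2,6-dimethylphenyl]-N-methoxy-N-methylacetamide; 7 tert-butyldimethyl(prop-2-yn-1-yloxy)silane
Product: 8 5-(tert-butyldimethylsilyloxy)-1-[3-(tert-butyldimethylsilyloxy)-2,6-dimethylphenyl]pent-3-yn-2-one
Conditions: 7, nBuLi, THF, −78 °C; then 5, −78 to −20 °C; aq. NH4Cl
Reagents that add atoms: none
Why: Weinreb ketone synthesis, in which the lithium acetylide adds once and the chelated tetrahedral adduct prevents over-addition and keeps the benzylic position protected until the quench.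

Step 7
Reactants: 8 5-(tert-butyldimethylsilyloxy)-1-[3-(tert-butyldimethylsilyloxy)-2,6-dimethylphenyl]pent-3-yn-2-one
Product: 9 (2S)-5-(tert-butyldimethylsilyloxy)-1-[3-(tert-butyldimethylsilyloxy)-2,6-dimethylphenyl]pent-3-yn-2-ol
Conditions: Ru[(S,S)-TsDPEN](p-cymene) (cat.), iPrOH, rt
Reagents that add atoms: none
Why: Noyori asymmetric transfer hydrogenation of an alkynyl ketone under base-free conditions, the alkynyl group being the π-recognized substituent, so that the (S,S) catalyst should set the (S)-carbinol (future C2).

Step 8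
Reactants: 9 (2S)-5-(tert-butyldimethylsilyloxy)-1-[3-(tert-butyldimethylsilyloxy)-2,6-dimethylphenyl]pent-3-yn-2-ol
Product: 10 (2S,3Z)-5-(tert-butyldimethylsilyloxy)-1-[3-(tert-butyldimethylsilyloxy)-2,6-dimethylphenyl]-3-(tributylstannyl)pent-3-en-2-ol
Conditions: [Cp*RuCl]4 (cat.), Bu3SnH, CH2Cl2, rt
Reagents that add atoms: tributyltin hydride, CCCC[SnH](CCCC)CCCC
Why: hydroxyl-directed ruthenium-catalysed trans-hydrostannation puts tin on the alkyne carbon next to the free carbinol and hydrogen trans to it, which fixes the alkene geometry (tin cis to CH2OTBS).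

Step 9
Reactants: 10 (2S,3Z)-5-(tert-butyldimethylsilyloxy)-1-[3-(tert-butyldimethylsilyloxy)-2,6-dimethylphenyl]-3-(tributylstannyl)pent-3-en-2-ol
Product: 11 methyl (2Z)-4-(tert-butyldimethylsilyloxy)-2-{(1S)-2-[3-(tert-butyldimethylsilyloxy)-2,6-dimethylphenyl]-1-hydroxyethyl}but-2-enoate
Conditions: Pd(OAc)2 (cat.), Ph3As (cat.), 1,4-benzoquinone, CF3CO2H (cat.), CO (1 atm), MeOH, rt
Reagents that add atoms: carbon monoxide, [C-]#[O+]; methanol, CO
Why: hydroxyl-assisted palladium-catalysed methoxycarbonylation of an alkenylstannane (Stille-type carbonylation with benzoquinone as reoxidant) replaces tin by CO2Me with retention, giving the Z enoate with CO2Me cis to CH2OTBS.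

Step 10
Reactants: 11 methyl (2Z)-4-(tert-butyldimethylsilyloxy)-2-{(1S)-2-[3-(tert-butyldimethylsilyloxy)-2,6-dimethylphenyl]-1-hydroxyethyl}but-2-enoate; 12 methyl chloroformate
Product: 13 methyl (2Z)-4-(tert-butyldimethylsilyloxy)-2-{(1S)-2-[3-(tert-butyldimethylsilyloxy)-2,6-dimethylphenyl]-1-(methoxycarbonyloxy)ethyl}but-2-enoate
Conditions: pyridine, CH2Cl2, 0 °C
Reagents that add atoms: none
Why: O-acylation of the secondary allylic alcohol with a chloroformate gives the allylic carbonate without touching the stereocentre, the phenol being silylated.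

Step 11
Reactants: 13 methyl (2Z)-4-(tert-butyldimethylsilyloxy)-2-{(1S)-2-[3-(tert-butyldimethylsilyloxy)-2,6-dimethylphenyl]-1-(methoxycarbonyloxy)ethyl}but-2-enoate
Product: 14 methyl (2Z)-4-(tert-butyldimethylsilyloxy)-2-[(1S)-2-(3-hydroxy-2,6-dimethylphenyl)-1-(methoxycarbonyloxy)ethyl]but-2-enoate
Conditions: KHF2, MeOH, rt
Reagents that add atoms: none
Why: bifluoride desilylation is selective for aryl over alkyl silyl ethers and is mildly acidic, so the phenol is released in its neutral form and the allylic carbonate is not triggered.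

Step 12
Reactants: 14 methyl (2Z)-4-(tert-butyldimethylsilyloxy)-2-[(1S)-2-(3-hydroxy-2,6-dimethylphenyl)-1-(methoxycarbonyloxy)ethyl]but-2-enoate
Product: 15 methyl (1R,8aR)-1-[(tert-butyldimethylsilyloxy)methyl]-5,8a-dimethyl-6-oxo-1,4,6,8a-tetrahydronaphthalene-2-carboxylate (ring A enoate fused to a ring B 2,5-cyclohexadienone; C10 CH2OTBS α, cis to the C9 methyl)
Conditions: Pd2(dba)3·CHCl3 (2.5 mol %), DACH-phenyl Trost ligand (7.5 mol %; enantiomer matched to carbonate 14), degassed CH2Cl2, 0 °C to rt, no added base
Reagents that add atoms: none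
Why: Proposed new method: zerovalent palladium ionizes the C2 carbonate with inversion to a 2-carbomethoxy π-allyl complex, the released methoxide (after loss of CO2) deprotonates the phenol, and the phenolate attacks the allyl terminus C10 through its para carbon C9 on the face away from the metal, forming C9–C10 and leaving the C1=C2 enoate; the closest known reactions are the palladium- and iridium-catalysed intramolecular allylic dearomatizations of phenols to spirodienones and the Tsuji–Trost chemistry of Morita–Baylis–Hillman carbonates, of which this fused para mode is an untested combination. Ring A closes in the 6-endo sense, with all three allyl carbons inside the ring, which is possible because the C3 tether sits in the anti position at C2 and reaches C10 along a path tilted only moderately from the allyl normal. C10 is controlled by the (S)-carbinol (inversion on ionization, inversion on attack, net syn SN2′) together with the syn position of C11 delivered by the Z alkene. C9 is controlled by the extended half-chair approach in which ring B points away from the ester-bearing C1 and only the C9 methyl lies over it, which places that methyl anti to C10–H, and the chiral ligand is chosen to reinforce this approach. The step needs para C-attack (C9) instead of ortho C-attack (C5), O-alkylation or elimination to a diene: oxygen cannot reach either allyl terminus without a strained bridged ring, para attack uses the larger phenolate coefficient and gives the more stable cross-conjugated dienone, and base-free conditions with a fast intramolecular capture disfavour elimination.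

Step 13
Reactants: 15 dienone (C10 CH2OTBS α)
Product: 16 7β,8β-epoxy enone (C7–C8 epoxide anti to the C9 methyl; C4=C5–C6=O retained)
Conditions: tBuOOH (decane), DBU, CH2Cl2, 0 °C to rt
Reagents that add atoms: tert-butyl hydroperoxide, CC(C)(C)OO
Why: Weitz–Scheffer nucleophilic epoxidation attacks only the disubstituted dienone alkene C7=C8 (the tetrasubstituted C4=C5 and the enoate are far less reactive) and, as in steroidal 1,4-dien-3-ones, from the face anti to the angular methyl, which sets the C8–O bond β.

Step 14
Reactants: 16 7β,8β-epoxy enone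
Product: 17 C8 β-hydroxy enone (C7 methylene, C6 ketone, C4=C5)
Conditions: (PhSe)2, NaBH4, AcOH, EtOH, 0 °C
Reagents that add atoms: none
Why: benzeneselenolate reductive opening of an α,β-epoxy ketone cleaves only the Cα–O bond at C7, so the C8 carbinol keeps the β configuration of the epoxide and the enone, ester and silyl ether are untouched.

Step 15
Reactants: 17 C8 β-hydroxy enone
Product: 18 C8 β-triethylsilyloxy enone
Conditions: TESOTf (1.1 equiv), 2,6-lutidine, CH2Cl2, −78 °C
Reagents that add atoms: triethylsilyl trifluoromethanesulfonate, CC[Si](CC)(CC)OS(=O)(=O)C(F)(F)F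
Why: silyl triflate silylation of the hindered axial alcohol blocks retro-aldol and β-elimination pathways and protonation of the enolate in the next step.

Step 16
Reactants: 18 C8 β-triethylsilyloxy enone; 19 allyl bromide
Product: 21 C5 β-allyl C6 ketone (C4–H β; C5 methyl α), via tributyltin enolate 20 (not isolated)
Conditions: Bu3SnH, AIBN (cat.), PhH, 80 °C; then 19, HMPA, 60 °C
Reagents that add atoms: tributyltin hydride, CCCC[SnH](CCCC)CCCC (tin stays only in 20)
Why: the O-stannyl ketyl radical chain (tin hydride conjugate reduction of an enone) is selective for the ketone over the ester, delivers hydrogen to C4 on the β face anti to the C9 methyl (trans ring fusion) and gives the C5=C6 tin enolate regiospecifically, which allyl bromide alkylates at C5 from the β face, again anti to the C9 methyl, so that the C5 methyl ends α.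

Step 17
Reactants: 21 C5 β-allyl C6 ketone
Product: 23 C6 gem-dichloride, via N-silylhydrazone 22 (not isolated)
Conditions: TBSNHNHTBS, Sc(OTf)3 (cat.), CHCl3, 23 to 55 °C; concentrate; then CuCl2, Et3N, MeOH, 0 °C to rt
Reagents that add atoms: copper dichloride, [Cu+2].[Cl-].[Cl-]; 1,2-bis(tert-butyldimethylsilyl)hydrazine, CC(C)(C)[Si](C)(C)NN[Si](C)(C)C(C)(C)C (atoms stay only in 22)
Why: the hydrazone-to-gem-dihalide transformation, in which divalent copper oxidizes the hydrazone to the diazo compound and delivers two chlorides to C6 with loss of N2, replaces the carbonyl oxygen without needing a substitution at the neopentyl-type carbon.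

Step 18
Reactants: 23 C6 gem-dichloride
Product: 24 C6 gem-dichloride C8,C11-diol
Conditions: HF·pyridine, THF/pyridine, 0 °C to rt
Reagents that add atoms: none
Why: fluoride desilylation removes both silyl ethers without affecting the dichloride, ester or alkenes, so that the C8 oxygen is a small hydroxyl group when C6 is set.

Step 19
Reactants: 24 C6 gem-dichloride C8,C11-diol
Product: 25 C6 α-chloride C8,C11-diol (C6–H β)
Conditions: Bu3SnH (1.1 equiv, slow addition), AIBN (cat.), PhH, 80 °C
Reagents that add atoms: none
Why: radical chain monodechlorination with tin hydride, in which the α-chloro C6 radical accepts hydrogen along the β axial direction, anti to the axial C5 methyl and away from the α face screened by the C5 and C9 methyls, leaving chlorine equatorial (α), while the remaining secondary C–Cl bond is abstracted much more slowly than a gem-dichloride.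

Step 20
Reactants: 25 C6 α-chloride C8,C11-diol; 26 2-methylbut-3-en-2-ol
Product: 27 triol with the (E)-4-hydroxy-4-methylpent-2-enyl side chain
Conditions: 26 (excess), RuCl2(H2IMes)(=CH–C6H4-2-OiPr) (second-generation Hoveyda–Grubbs catalyst, cat.), CH2Cl2, 40 °C
Reagents that add atoms: none
Why: olefin cross-metathesis of the terminal allyl group with a hindered tertiary allylic alcohol that homodimerizes slowly should give the E disubstituted alkene, the ring A enoate being inert.

Step 21
Reactants: 27 triol with the (E)-4-hydroxy-4-methylpent-2-enyl side chain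
Product: 28 target, methyl 6α-chloro-10α-formyl-8β-hydroxy-5β-[(2E)-4-hydroxy-4-methylpent-2-en-1-yl]-5α,9α-dimethyl bicyclic enoate (CNP0167913.1)
Conditions: TEMPO (cat.), PhI(OAc)2, CH2Cl2, rt
Reagents that add atoms: none
Why: oxoammonium (TEMPO) oxidation is selective for the primary C11 alcohol over the hindered secondary and the tertiary alcohols and stops at the aldehyde, the axial C8 hydroxyl being badly placed to form a lactol, and the near-neutral medium should leave the C10 stereocentre intact.

**Compound list**

1 | 2-(2,6-dimethylphenyl)acetic acid | Cc1cccc(C)c1CC(=O)O | starting material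
2 | 2-(3-bromo-2,6-dimethylphenyl)acetic acid | Cc1ccc(Br)c(C)c1CC(=O)O | intermediate
3 | 2-(3-hydroxy-2,6-dimethylphenyl)acetic acid | Cc1ccc(O)c(C)c1CC(=O)O | intermediate
4 | 2-(3-hydroxy-2,6-dimethylphenyl)-N-methoxy-N-methylacetamide | Cc1ccc(O)c(C)c1CC(=O)N(C)OC | intermediate
5 | 2-[3-(tert-butyldimethylsilyloxy)-2,6-dimethylphenyl]-N-methoxy-N-methylacetamide | Cc1ccc(O[Si](C)(C)C(C)(C)C)c(C)c1CC(=O)N(C)OC | intermediate
6 | prop-2-yn-1-ol | C#CCO | starting material
7 | tert-butyldimethyl(prop-2-yn-1-yloxy)silane | C#CCO[Si](C)(C)C(C)(C)C | intermediate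
8 | 5-(tert-butyldimethylsilyloxy)-1-[3-(tert-butyldimethylsilyloxy)-2,6-dimethylphenyl]pent-3-yn-2-one | Cc1ccc(O[Si](C)(C)C(C)(C)C)c(C)c1CC(=O)C#CCO[Si](C)(C)C(C)(C)C | intermediate
9 | (2S)-5-(tert-butyldimethylsilyloxy)-1-[3-(tert-butyldimethylsilyloxy)-2,6-dimethylphenyl]pent-3-yn-2-ol | Cc1ccc(O[Si](C)(C)C(C)(C)C)c(C)c1C[C@H](O)C#CCO[Si](C)(C)C(C)(C)C | intermediate
10 | (2S,3Z)-5-(tert-butyldimethylsilyloxy)-1-[3-(tert-butyldimethylsilyloxy)-2,6-dimethylphenyl]-3-(tributylstannyl)pent-3-en-2-ol | Cc1ccc(O[Si](C)(C)C(C)(C)C)c(C)c1C[C@H](O)/C([Sn](CCCC)(CCCC)CCCC)=C/CO[Si](C)(C)C(C)(C)C | intermediate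
11 | methyl (2Z)-4-(tert-butyldimethylsilyloxy)-2-{(1S)-2-[3-(tert-butyldimethylsilyloxy)-2,6-dimethylphenyl]-1-hydroxyethyl}but-2-enoate | Cc1ccc(O[Si](C)(C)C(C)(C)C)c(C)c1C[C@H](O)/C(C(=O)OC)=C/CO[Si](C)(C)C(C)(C)C | intermediate
12 | methyl chloroformate | COC(=O)Cl | starting material
13 | methyl (2Z)-4-(tert-butyldimethylsilyloxy)-2-{(1S)-2-[3-(tert-butyldimethylsilyloxy)-2,6-dimethylphenyl]-1-(methoxycarbonyloxy)ethyl}but-2-enoate | Cc1ccc(O[Si](C)(C)C(C)(C)C)c(C)c1C[C@H](OC(=O)OC)/C(C(=O)OC)=C/CO[Si](C)(C)C(C)(C)C | intermediate
14 | methyl (2Z)-4-(tert-butyldimethylsilyloxy)-2-[(1S)-2-(3-hydroxy-2,6-dimethylphenyl)-1-(methoxycarbonyloxy)ethyl]but-2-enoate | Cc1ccc(O)c(C)c1C[C@H](OC(=O)OC)/C(C(=O)OC)=C/CO[Si](C)(C)C(C)(C)C | intermediate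
15 | methyl (1R,8aR)-1-[(tert-butyldimethylsilyloxy)methyl]-5,8a-dimethyl-6-oxo-1,4,6,8a-tetrahydronaphthalene-2-carboxylate (dienone; C10 CH2OTBS α) | COC(=O)C1=CCC2=C(C)C(=O)C=C[C@]2(C)[C@H]1CO[Si](C)(C)C(C)(C)C | intermediate
16 | 7β,8β-epoxide of 15 (epoxy enone) | COC(=O)C1=CCC2=C(C)C(=O)[C@@H]3O[C@@H]3[C@]2(C)[C@H]1CO[Si](C)(C)C(C)(C)C | intermediate
17 | C8 β-hydroxy enone (C6 ketone, C4=C5, C11 OTBS) | COC(=O)C1=CCC2=C(C)C(=O)C[C@H](O)[C@]2(C)[C@H]1CO[Si](C)(C)C(C)(C)C | intermediate
18 | C8 β-triethylsilyloxy enone | COC(=O)C1=CCC2=C(C)C(=O)C[C@H](O[Si](CC)(CC)CC)[C@]2(C)[C@H]1CO[Si](C)(C)C(C)(C)C | intermediate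
19 | allyl bromide | C=CCBr | starting material
20 | tributyltin enolate (C5=C6–OSnBu3, C4–H β) | COC(=O)C1=CC[C@H]2C(C)=C(O[Sn](CCCC)(CCCC)CCCC)C[C@H](O[Si](CC)(CC)CC)[C@]2(C)[C@H]1CO[Si](C)(C)C(C)(C)C | intermediate
21 | C5 β-allyl C6 ketone (C4–H β, C5 methyl α, C8 OTES, C11 OTBS) | COC(=O)C1=CC[C@H]2[C@](C)(CC=C)C(=O)C[C@H](O[Si](CC)(CC)CC)[C@]2(C)[C@H]1CO[Si](C)(C)C(C)(C)C | intermediate
22 | C6 N-(tert-butyldimethylsilyl)hydrazone of 21 | COC(=O)C1=CC[C@H]2[C@](C)(CC=C)C(=NN[Si](C)(C)C(C)(C)C)C[C@H](O[Si](CC)(CC)CC)[C@]2(C)[C@H]1CO[Si](C)(C)C(C)(C)C | intermediate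
23 | C6 gem-dichloride (C8 OTES, C11 OTBS) | COC(=O)C1=CC[C@H]2[C@](C)(CC=C)C(Cl)(Cl)C[C@H](O[Si](CC)(CC)CC)[C@]2(C)[C@H]1CO[Si](C)(C)C(C)(C)C | intermediate
24 | C6 gem-dichloride C8,C11-diol | COC(=O)C1=CC[C@H]2[C@](C)(CC=C)C(Cl)(Cl)C[C@H](O)[C@]2(C)[C@H]1CO | intermediate
25 | C6 α-chloride C8,C11-diol (5β-allyl) | COC(=O)C1=CC[C@H]2[C@](C)(CC=C)[C@@H](Cl)C[C@H](O)[C@]2(C)[C@H]1CO | intermediate
26 | 2-methylbut-3-en-2-ol | C=CC(C)(C)O | starting material
27 | triol with the (E)-4-hydroxy-4-methylpent-2-enyl side chain (C11 alcohol) | COC(=O)C1=CC[C@H]2[C@](C)(C/C=C/C(C)(C)O)[C@@H](Cl)C[C@H](O)[C@]2(C)[C@H]1CO | intermediate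
28 | CNP0167913.1: methyl 6α-chloro-10α-formyl-8β-hydroxy-5β-[(2E)-4-hydroxy-4-methylpent-2-en-1-yl]-5α,9α-dimethyl bicyclic enoate (4β-H) | COC(=O)C1=CC[C@H]2[C@](C)(C/C=C/C(C)(C)O)[C@@H](Cl)C[C@H](O)[C@]2(C)[C@H]1C=O | target

**Totals and risks**

Total step count: 21. Longest linear sequence: 20 steps (1 to 28 through steps 1–4 and 6–21; step 5 is the only side branch).

The three steps most likely to fail:

Step 12 (key step). After ionization the π-allyl complex may lose a hydrogen from C3 or C11 and give a conjugated diene instead of closing the ring. The phenolate may also attack through its ortho carbon C5, which is likewise a six-membered closure. Syn/anti isomerization of the π-allyl before attack would erode the relay from C2 to C10, and a mismatched ligand could present the wrong C9 face. The fallback sets out from 14 and comes back at 15, and it uses two known reaction types without any metal: base-mediated alkylative dearomatization of a phenol and addition–elimination (SN2′) substitution of a Morita–Baylis–Hillman carbonate. Catalytic Cs2CO3 in MeCN at 0 °C to rt generates the phenolate, its para carbon adds to the enoate β-carbon C10 (6-endo-trig), and the ester enolate expels methyl carbonate from C2 (E1cB) to give 15 directly, with no new compound on the way. Stereocontrol then rests on 1,2-induction from C2: the rotamer with C2–H eclipsing the alkene puts the tether on the same alkene face as in the palladium pathway. The enantiomeric purity of 15 would have to be checked at this point.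

Step 16. The stannyl ketyl chain may stall at the hindered tetrasubstituted enone. Hydrogen may reach C4 on the α face (cis fusion) because the axial C8 silyloxy group crowds the β face. The hindered tin enolate may allylate slowly or on oxygen. The fallback sets out from 18 and comes back at 21 and separates reduction from C–C bond formation by ionic chemistry. Rhodium-catalysed 1,4-hydrosilylation (RhCl(PPh3)3, Et3SiH, PhH, 60 °C) should deliver hydride to C4 from the β face and give the C5=C6 triethylsilyl enol ether F1. Tsuji allylation of this silyl enol ether (Pd2(dba)3·CHCl3, dppe, allyl methyl carbonate, THF, 65 °C) then forms the C5 quaternary centre from the β face and returns 21.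

Step 17. The diazo or copper carbenoid species generated at the neopentyl-type C6 may collapse by a 1,2-hydride shift from C7 or by loss of HCl to an alkene or vinyl chloride, or it may add to the neighbouring allyl group, instead of taking up two chlorides. The fallback sets out from 21 and comes back at 25 and replaces the carbonyl route by radical deoxychlorination of an alcohol. NaBH4 in MeOH at 0 °C reduces the ketone to the C6 alcohol F2 (the α, equatorial epimer is expected, though either would serve). Methyl chlorooxoacetate with Et3N and DMAP gives the methyl oxalate F3, and one equivalent of CsOH·H2O in THF/H2O gives the cesium oxalate F4. Visible-light photoredox decarboxylation (Ir[dF(CF3)ppy]2(dtbbpy)PF6, ethyl trichloroacetate, blue LED) generates the C6 radical, which abstracts chlorine to give the bis-silyl monochloride F5. HF·pyridine then returns 25. In this variant chlorine, not hydrogen, is the last group delivered to C6, so the C6 epimer ratio depends on the β-axial C8 silyl ether screening the β face, and the epimers may need to be separated.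

**Further compounds**

F0 | step 12 | none | none
F1 | step 16 | C5=C6 triethylsilyl enol ether of 18 (C4–H β) | COC(=O)C1=CC[C@H]2C(C)=C(O[Si](CC)(CC)CC)C[C@H](O[Si](CC)(CC)CC)[C@]2(C)[C@H]1CO[Si](C)(C)C(C)(C)C
F2 | step 17 | C6 α-alcohol from 21 (C8 OTES, C11 OTBS) | COC(=O)C1=CC[C@H]2[C@](C)(CC=C)[C@@H](O)C[C@H](O[Si](CC)(CC)CC)[C@]2(C)[C@H]1CO[Si](C)(C)C(C)(C)C
F3 | step 17 | C6 methyl oxalate of F2 | COC(=O)C1=CC[C@H]2[C@](C)(CC=C)[C@@H](OC(=O)C(=O)OC)C[C@H](O[Si](CC)(CC)CC)[C@]2(C)[C@H]1CO[Si](C)(C)C(C)(C)C
F4 | step 17 | C6 cesium oxalate of F2 | COC(=O)C1=CC[C@H]2[C@](C)(CC=C)[C@@H](OC(=O)C(=O)[O-])C[C@H](O[Si](CC)(CC)CC)[C@]2(C)[C@H]1CO[Si](C)(C)C(C)(C)C.[Cs+]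
F5 | step 17 | C6 α-chloride with C8 OTES and C11 OTBS | COC(=O)C1=CC[C@H]2[C@](C)(CC=C)[C@@H](Cl)C[C@H](O[Si](CC)(CC)CC)[C@]2(C)[C@H]1CO[Si](C)(C)C(C)(C)C
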